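## The problem

The target is a trans-fused eremophilane. Ring A (C1–C5, C10) and ring B (C5–C10) share the C5–C10 bond, and the quaternary C5 carries a methyl group (C14) cis to the C4 methyl (C15) and anti to H-10. Seven stereocentres lie on the decalin (C3, C4, C5, C7, C8, C9, C10) and an eighth (C4', R) in the acyl chain. In the chair–chair form the C5 methyl is axial on both rings and every other substituent except the 8α-hydroxyl is equatorial. The axial methyl can therefore steer reagents to the α face at C3, C4, C9 and C10, the equatorial isopropenyl group at C7 is the thermodynamic epimer next to a C8 carbonyl, and the axial 8α-hydroxyl needs a kinetic, equatorial hydride delivery. C5 has no neighbour that could control it and must be set by absolute stereocontrol; the remote side-chain centre is best bought.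

The fragile parts are four:

- the (Z)-4-acyloxy-2-enoate, which isomerises to E on activation and lactonises to a butenolide once the 4-oxygen is free;
- the angelate, which drifts to the tiglate;
- the isopropenyl group, which survives neither hydrogenation nor selenium dioxide;
- the cis-8,9-diol, which must be told apart from the C3 hydroxyl when the ester is attached.

A further trap is the ring fusion: next to a C1 ketone, a decalone with the angular methyl on the far fusion carbon is estimated to be close to thermoneutral between cis and trans, so base epimerisation of C10 cannot be relied on.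

The feature that opens a short entry is the substitution of C5: a methyl, C4, and the two ring B arms C6 and C10. If ring B is a cyclohexa-2,5-dienone with its carbonyl at C8 and C4 is a trigonal methylene carbon, C5 is prochiral, its two arms are enantiotopic, and closing ring A onto one of them creates the quaternary centre.

## Retrosynthesis

Ester and Z-alkene. Target 34 is taken back to its 8,9-acetonide 33, so that the C3 hydroxyl is the only free one when the chain is attached. The O3–C1' bond is not cut at the Z-enoic acid stage, since activating such an acid invites Z-to-E isomerisation. The C2'=C3' bond is first returned to an alkyne (33 ⇒ 32), and the ester bond is cut in 32 to give alcohol 25 and ynoic acid 31. Compound 25 has lost the chain, one stereocentre and every alkene-geometry question. The forward reactions must acylate a secondary equatorial alcohol without disturbing a 4-acyloxy-2-ynoate, add hydrogen syn to the alkyne while ignoring a 1,1-disubstituted and a trisubstituted alkene, and hydrolyse an acetal in the presence of two esters.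

Side-chain acid. Acid 31 is cut at C1'–C2' (carboxylation of the terminal alkyne 29) and 29 at the angelate C–O bond, giving alcohol 26 and angelic acid 27. Attaching the angelate first means that a free 4-hydroxy-2-ynoate, prone to redox isomerisation and later to lactonisation, never exists. The stereocentre is bought with 26.

C8, C9 and C10. Acetonide 25 comes from triol 24, and 24 from hydroxy ketone 23 by cutting the C8–H bond; a bulky hydride gives the axial alcohol between two equatorial neighbours. In 23 the C9–O and C10–H bonds are cut together, back to the Δ9-enone 21. This is preferred to hydroxylating a saturated ketone, where C7 and C9 compete, and to epimerising C10 with base. Dissolving-metal reduction protonates C10 axially, anti to C14, and leaves the enolate at C8–C9 only, where oxygen enters anti to the syn-axial methyl. Two stereocentres are removed and the ring-fusion problem becomes a classical one.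

C7. Enone 21 is cut at C6–H/C7–H (conjugate reduction of trienone 20) and at C7–C11 (cross-coupling of iodide 19, itself from dienone 18). An isopropenyl group α to a ketone is not cleanly available by aldol–dehydration, which ends in the conjugated isopropylidene ketone; coupling at the α-carbon of an iodoenone has no regiochemical ambiguity. In 18 only the C6–C7 arm has a β-hydrogen, which directs both the iodination and the later hydride addition.

C3 and C4. Dienone 18 is cut at the C4–H bond (hydrogenation of the exocyclic alkene of 17) and 17 at C3–O (allylic oxidation of 16). These two operations are the reason ring A is finished before C11–C13 arrive, since both would also attack an isopropenyl group. In 16 the exocyclic methylene is the only electron-rich alkene and C3 its only allylic CH2. Ring A is a chair with C14 axial, so oxygen and then hydrogen are expected on the α face. Compound 16 has one stereocentre, C5.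

C10 erased, C1 deoxygenated. Trienone 16 is taken back to enone 14 by removing the C9=C10 double bond, and 14 to ene-dione 11 by restoring the C1 oxygen (via 13 and 12). The dehydrogenation 14 → 16 deliberately deletes the cis C10 centre that the ring closure sets and gives ring A a single predictable conformation. The C1 oxygen is removed by reducing the saturated ketone in the presence of the enone and deoxygenating the alcohol by a radical chain.

Key disconnection. Ene-dione 11 is cut at C1–C10. The precursor 10 is an achiral cyclohexadienone with an aldehyde tether. The forward reaction must make an acyl anion equivalent at C1, add it to one of two enantiotopic β-carbons, and close a six-membered ring. The cis fusion this imposes is accepted because C10 is reset later.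

Dienone aldehyde. Aldehyde 10 comes from acetal 9, 9 from the 1,4-diene 8 by oxidation of the doubly allylic CH2, 8 from ketone 7 by methylenation, and 7 from acid 3 and bromoacetal 4 by acylation of the derived Grignard reagent. Acid 3 is the reductive methylation product of benzoic acid 1, so the quaternary carbon is made on an aromatic ring with no stereochemical issue.

## Roads not taken

Alternative 1: The cut is C6–C7. A ring A building block A1 would already hold C3, C4, C5 and C10, a neopentyl iodide at C6 and, on C10, the C9–C8 acetonide ending in a 2-methylallyl phenyl sulfone. Under radical chain conditions the primary C6 radical adds 6-exo to C7, the sulfonyl radical leaves, and A2 results with ring B closed and the isopropenyl group on C7.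

- Merits: a neopentyl radical is not hindered the way a neopentyl electrophile is. The isopropenyl group is created after all oxidations and reductions. A2 is a desilylation, an esterification, a semi-hydrogenation and a deprotection from the target.
- Weak points: six stereocentres, including the quaternary C5 flanked by C4 and C10, must be in place before the key step, and the key step offers no help with any of them. The 6-exo closure competes with direct reduction of the radical. The C7 configuration rests on a chair-like transition state only.
- Comparison: this road is better in the end game and in never exposing the isopropenyl group to redox reagents. The chosen plan sets against it the creation of C5 by a catalyst from flat, achiral material, followed by centres that are each placed under the control of the axial methyl. Its price is the redox traffic on ring B.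

Alternative 2: The cut is C7–C8. A3 is a ring A aldehyde carrying a prenyl group on C5 and an α-silyloxy aldehyde (C9, C8) on C10. With Me2AlCl the aldehyde and the trisubstituted alkene undergo a carbonyl-ene reaction that forms C7–C8, closes ring B and turns the prenyl group into the isopropenyl group, giving A4.

- Merits: atom economy, two stereocentres in the ring-forming step, and a robust prenyl group that becomes the sensitive isopropenyl group only at the end.
- Weak points: the chair transition state puts both new substituents equatorial, so A4 has the 8β-hydroxyl and is epimeric with the target at C8. An oxidation and a LiBH(s-Bu)3 reduction would still be needed, and the ketone stage reopens C7 to epimerisation. The α-silyloxy aldehyde is configurationally labile under the Lewis acid. C3, C4, C5, C9 and C10 must all be made beforehand on a monocyclic ring.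
- Comparison: this road equals the chosen plan in needing the late hydride step and beats it in steps after ring closure and in avoiding a cross-coupling. The chosen plan answers with a catalytic origin for C5, with C9 and C10 drawn from one dissolving-metal operation, and with a key-step substrate that carries no stereocentre.

Alternative 3: The cut is C5–C10 and C3–C4 at once. A5 is an acyclic triene in which an E-configured β-methyl enoate (C15, C4, C5) is linked through C6–C9, carrying the C7, C8 and C9 centres, to a 1-silyloxy diene (C10, C1, C2, C3). An intramolecular Diels–Alder reaction gives the octalin A6 with both rings and four new stereocentres.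

- Merits: the largest gain in complexity per step, direct access to the trans fusion, and the C3 oxygen delivered by the diene.
- Weak points: the dienophile carbon that becomes the quaternary C5 is β,β-disubstituted, and such enoates react sluggishly. Endo/exo and facial selectivity hang on three remote centres. In A6 the C3 oxygen is on the β face, cis to C15, so it would have to be inverted. C15 arrives as an ester and needs several steps to become a methyl group. The C1=C2 alkene must be reduced beside an isopropenyl group.
- Comparison: in convergence and bonds formed per step this road is superior. The chosen plan sets against it that every stereocentre is introduced by a separately controllable reaction, that C5 is set by a catalyst and not by relay from C7–C9, and that no carbon has to change oxidation level merely to become a methyl group.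

Key step: step 6

Conventions and assumptions:

- Bicyclic compounds carry eremophilane numbering (ring A: C1–C5 and C10; ring B: C5–C10; C14 on C5, C15 on C4, C11–C13 on C7). β is the face of the C5 methyl group, α the other face. Compounds without C11–C13 are named as 11,12,13-trinoreremophilanes. Absolute configuration is that of the SMILES strings (5R in the target).
- (R)-Pent-1-yn-3-ol 26 is taken as a purchasable single enantiomer.
- Both antipodes of the triazolium salt of step 6 are available. Which one leads to 11 and not to its mirror image is settled in the first cyclisation run.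
- The C1 carbinol centre of 12 and 13 is removed in step 9 and is left undefined.

Step 1
Reactants: 1 benzoic acid
Product: 3 1-methylcyclohexa-2,5-diene-1-carboxylic acid, via dilithium dienediolate 2 (not isolated)
Conditions: Li, NH3(l), THF, −78 °C; MeI, −78 °C to rt; aq. HCl
Reagents that add atoms: iodomethane, CI
Why: Birch reduction of the benzoate stops at the cross-conjugated dienediolate, which is alkylated at the carboxyl-bearing carbon (Birch reductive alkylation); the quaternary carbon is formed without any stereochemical issue.

Step 2
Reactants: 3 1-methylcyclohexa-2,5-diene-1-carboxylic acid; 4 2-(2-bromoethyl)-1,3-dioxolane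
Product: 7 3-(1,3-dioxolan-2-yl)-1-(1-methylcyclohexa-2,5-dien-1-yl)propan-1-one, via acid chloride 5 (not isolated), via Grignard reagent 6 (not isolated)
Conditions: 3, (COCl)2, DMF (cat.), CH2Cl2, 0 °C to rt, evaporate; 4, Mg, THF, 25 °C; then 5 + 6, CuI (5 mol%), THF, −78 °C
Reagents that add atoms: none
Why: Copper-catalysed acylation of a Grignard reagent by an acid chloride stops at the ketone, the more so as the carbonyl is flanked by a quaternary carbon; the acetal Grignard reagent is a standard three-carbon aldehyde synthon.

Step 3
Reactants: 7 3-(1,3-dioxolan-2-yl)-1-(1-methylcyclohexa-2,5-dien-1-yl)propan-1-one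
Product: 8 2-[3-(1-methylcyclohexa-2,5-dien-1-yl)but-3-en-1-yl]-1,3-dioxolane
Conditions: Ph3PCH3Br, KOt-Bu, THF, 0 °C to 65 °C
Reagents that add atoms: methyltriphenylphosphonium bromide, C[P+](c1ccccc1)(c1ccccc1)c1ccccc1.[Br-]
Why: Wittig methylenation; ketones next to a quaternary carbon react with the unstabilised ylide on warming, and reversible enolisation on the CH2 side does no harm.

Step 4
Reactants: 8 2-[3-(1-methylcyclohexa-2,5-dien-1-yl)but-3-en-1-yl]-1,3-dioxolane
Product: 9 4-[4-(1,3-dioxolan-2-yl)but-1-en-2-yl]-4-methylcyclohexa-2,5-dien-1-one
Conditions: (C5H5NH)2Cr2O7, t-BuOOH, Celite, benzene, rt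
Reagents that add atoms: tert-butyl hydroperoxide, CC(C)(C)OO
Why: Chromium-mediated hydroperoxide oxidation of the doubly allylic ring CH2 is the established way from 3,3-disubstituted cyclohexa-1,4-dienes to 4,4-disubstituted cyclohexa-2,5-dienones (allylic oxidation); the singly allylic chain CH2 is much less reactive.

Step 5
Reactants: 9 4-[4-(1,3-dioxolan-2-yl)but-1-en-2-yl]-4-methylcyclohexa-2,5-dien-1-one
Product: 10 4-(1-methyl-4-oxocyclohexa-2,5-dien-1-yl)pent-4-enal
Conditions: 1 M HCl, THF, rt
Reagents that add atoms: water, O
Why: Acid hydrolysis of the dioxolane; dilute acid at room temperature is far below what a dienone–phenol rearrangement or alkene migration would need.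

Step 6
Reactants: 10 4-(1-methyl-4-oxocyclohexa-2,5-dien-1-yl)pent-4-enal
Product: 11 (10βH)-11,12,13-trinoreremophila-4(15),6-diene-1,8-dione (cis-fused)
Conditions: 2-(pentafluorophenyl)-5a,10b-dihydro-4H,6H-indeno[2,1-b][1,2,4]triazolo[4,3-d][1,4]oxazin-2-ium tetrafluoroborate (one antipode, 10 mol%), KN(SiMe3)2 (10 mol%), toluene, 23 °C
Reagents that add atoms: none
Why: Deprotonation of the triazolium salt gives the carbene, which adds to the aldehyde of 10 and after proton transfer forms a nucleophilic enaminol (acyl anion equivalent); its C1 attacks the β-carbon C10 of one enone arm, the enolate is protonated at C9, and collapse of the tetrahedral intermediate releases the carbene (intramolecular Stetter reaction). The closest known reaction type is the carbene-catalysed enantioselective Stetter desymmetrisation of 4,4-disubstituted cyclohexa-2,5-dienones bearing a tethered aldehyde. Ring A closes in the 6-exo-trig mode, and C1–C10 is the only skeletal bond formed. C5 is controlled by the catalyst, which chooses between the two enantiotopic enone arms. C10 is controlled by the tether, because the acyl carbon can reach only the dienone face on which the C4 chain sits, so the fusion is cis. The step needs enantiotopic-group selectivity alone: the substrate has a mirror plane through C5 and C8 and no stereocentre, and the trigonal C4 stiffens the tether and holds C1 over C10. Self-condensation of the aldehyde is kept down by the intramolecular acceptor and by dilution.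

Step 7
Reactants: 11 (10βH)-11,12,13-trinoreremophila-4(15),6-diene-1,8-dione
Product: 12 (10βH)-1ξ-hydroxy-11,12,13-trinoreremophila-4(15),6-dien-8-one
Conditions: NaBH4, MeOH/CH2Cl2 (1:1), −78 °C
Reagents that add atoms: none
Why: At low temperature borohydride reduces a saturated ketone much faster than a conjugated enone (chemoselective carbonyl reduction); the new C1 centre is deleted in step 9, so its configuration does not matter.

Step 8
Reactants: 12 (10βH)-1ξ-hydroxy-11,12,13-trinoreremophila-4(15),6-dien-8-one
Product: 13 O-phenyl thionocarbonate of 12
Conditions: PhOC(S)Cl, pyridine, DMAP (cat.), CH2Cl2, rt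
Reagents that add atoms: O-phenyl chlorothionoformate, S=C(Cl)Oc1ccccc1
Why: Acylation of the secondary alcohol under conditions too weakly basic to enolise the enone gives the radical precursor for the Barton–McCombie reaction.

Step 9
Reactants: 13 O-phenyl thionocarbonate of 12
Product: 14 (10βH)-11,12,13-trinoreremophila-4(15),6-dien-8-one
Conditions: Bu3SnH, AIBN (cat.), toluene, 100 °C
Reagents that add atoms: none
Why: Barton–McCombie deoxygenation; the secondary C1 radical has no alkene within reach of a favourable ring closure and is reduced by the stannane.

Step 10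
Reactants: 14 (10βH)-11,12,13-trinoreremophila-4(15),6-dien-8-one
Product: 16 11,12,13-trinoreremophila-4(15),6,9-trien-8-one, via silyl dienol ether 15 (not isolated)
Conditions: LiN(i-Pr)2, Me3SiCl, THF, −78 °C; then Pd(OAc)2 (1.05 equiv), MeCN, rt
Reagents that add atoms: none
Why: Saegusa–Ito oxidation: kinetic deprotonation of the enone at C9 and silylation give the 2-silyloxy diene, which Pd(OAc)2 converts into the cross-conjugated dienone. C10 becomes trigonal, which erases the cis fusion left by step 6 and fixes ring A as a chair with the C5 methyl axial.

Step 11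
Reactants: 16 11,12,13-trinoreremophila-4(15),6,9-trien-8-one
Product: 17 3α-hydroxy-11,12,13-trinoreremophila-4(15),6,9-trien-8-one
Conditions: SeO2 (0.5 equiv), t-BuOOH, CH2Cl2, 0 °C to rt
Reagents that add atoms: selenium dioxide, O=[Se]=O; tert-butyl hydroperoxide, CC(C)(C)OO
Why: Allylic hydroxylation by ene reaction and [2,3]-sigmatropic shift; the exocyclic methylene is the only electron-rich alkene and C3 its only allylic CH2. In the rearrangement the selenium-bearing CH2 and the incoming oxygen should avoid the β face, where both would clash with the axial C5 methyl, so the 3α (equatorial) alcohol is expected.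

Step 12
Reactants: 17 3α-hydroxy-11,12,13-trinoreremophila-4(15),6,9-trien-8-one
Product: 18 3α-hydroxy-11,12,13-trinoreremophila-6,9-dien-8-one
Conditions: [Ir(cod)(PCy3)(py)]PF6 (2.5 mol%), H2 (1 atm), CH2Cl2, 0 °C, stopped after one equivalent
Reagents that add atoms: none
Why: Hydroxyl-directed hydrogenation: iridium bound to the 3α-hydroxyl adds hydrogen to the α face of the exocyclic alkene, the face that sterics also favour because the β face is screened by the adjacent axial methyl, so C15 ends up β (equatorial). The hindered, electron-poor dienone alkenes are much poorer ligands for the cationic metal.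

Step 13
Reactants: 18 3α-hydroxy-11,12,13-trinoreremophila-6,9-dien-8-one
Product: 19 3α-hydroxy-7-iodo-11,12,13-trinoreremophila-6,9-dien-8-one
Conditions: I2, pyridine, CH2Cl2, rt
Reagents that add atoms: iodine, II
Why: α-Iodination of an enone by reversible addition of pyridine to the β-carbon, iodination of the enolate and elimination; only C6 is a β-carbon that bears hydrogen and is open to the nucleophile, so iodine enters at C7.

Step 14
Reactants: 19 3α-hydroxy-7-iodo-11,12,13-trinoreremophila-6,9-dien-8-one
Product: 20 3α-hydroxyeremophila-6,9,11-trien-8-one
Conditions: 2-isopropenyl-4,4,5,5-tetramethyl-1,3,2-dioxaborolane, Pd(dppf)Cl2 (5 mol%), K3PO4, THF/H2O, 50 °C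
Reagents that add atoms: 2-isopropenyl-4,4,5,5-tetramethyl-1,3,2-dioxaborolane, CC(=C)B1OC(C)(C)C(C)(C)O1
Why: Suzuki–Miyaura coupling of an α-iodoenone with an alkenylboronate; the electron-poor vinyl iodide undergoes oxidative addition readily and the free hydroxyl is tolerated.

Step 15
Reactants: 20 3α-hydroxyeremophila-6,9,11-trien-8-one
Product: 21 3α-hydroxy-7βH-eremophila-9,11-dien-8-one
Conditions: [(Ph3P)CuH]6 (0.35 equiv), H2O (2 equiv), benzene, rt; then DBU (5 mol%), CH2Cl2, 0 °C, short
Reagents that add atoms: none
Why: Copper hydride conjugate reduction delivers hydride to C6, the only β-carbon that is not fully substituted, and the copper enolate is protonated at C7. C7 remains epimerisable and a brief base treatment lets it settle with the isopropenyl group α (pseudo-equatorial), since the β epimer would sit syn to the C5 methyl; kinetic protonation of the dienolate at the α-carbon is faster than the γ-protonation that would conjugate the side-chain alkene.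

Step 16
Reactants: 21 3α-hydroxy-7βH-eremophila-9,11-dien-8-one
Product: 23 3α,9α-dihydroxy-7βH,10αH-eremophil-11-en-8-one, via dilithium enolate 22 (not isolated)
Conditions: Li (2.2 equiv), NH3(l)/THF, −78 °C; evaporate NH3; 2-(phenylsulfonyl)-3-phenyloxaziridine, THF, −78 °C; aq. NH4Cl
Reagents that add atoms: 2-(phenylsulfonyl)-3-phenyloxaziridine, O=S(=O)(c1ccccc1)N1OC1c1ccccc1
Why: Dissolving-metal (Birch-type) reduction of the octalone: the C10 carbanion is protonated axially, anti to the angular methyl, with the substrate hydroxyl as the one equivalent of proton donor, which gives the trans fusion and leaves the enolate regiospecifically at C8–C9. Oxaziridine hydroxylation of this enolate occurs on the α face, because the axial β approach to C9 is blocked by the syn-axial C5 methyl, so the 9-hydroxyl is α and equatorial.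

Step 17
Reactants: 23 3α,9α-dihydroxy-7βH,10αH-eremophil-11-en-8-one
Product: 24 7βH,10αH-eremophil-11-ene-3α,8α,9α-triol
Conditions: LiBH(s-Bu)3 (4 equiv), THF, −78 °C; aq. NH4Cl
Reagents that add atoms: none
Why: The bulky hydride attacks the cyclohexanone along the equatorial direction between the two equatorial neighbours and gives the axial 8α-alcohol, cis to the 9α-hydroxyl (ketone reduction under steric approach control).

Step 18
Reactants: 24 7βH,10αH-eremophil-11-ene-3α,8α,9α-triol
Product: 25 8α,9α-O-isopropylidene-7βH,10αH-eremophil-11-ene-3α,8α,9α-triol
Conditions: 2,2-dimethoxypropane, pyridinium p-toluenesulfonate (cat.), acetone, rt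
Reagents that add atoms: 2,2-dimethoxypropane, COC(C)(C)OC
Why: Only the cis-8,9-diol can close a five-membered acetonide (acetalisation), which leaves the C3 hydroxyl as the single free alcohol; any mixed acetal at C3 is lost on aqueous work-up.

Step 19
Reactants: 26 (R)-pent-1-yn-3-ol; 27 angelic acid
Product: 29 (R)-pent-1-yn-3-yl (Z)-2-methylbut-2-enoate, via mixed anhydride 28 (not isolated)
Conditions: 27, 2,4,6-trichlorobenzoyl chloride, Et3N, toluene, rt; then 26, 80 °C
Reagents that add atoms: none
Why: Yamaguchi-type mixed anhydride acylation; without a nucleophilic catalyst the alcohol attacks the less hindered angeloyl carbonyl and the Z geometry of the angelate is kept.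

Step 20
Reactants: 29 (R)-pent-1-yn-3-yl (Z)-2-methylbut-2-enoate
Product: 31 (R)-4-[(Z)-2-methylbut-2-enoyloxy]hex-2-ynoic acid, via lithium acetylide 30 (not isolated)
Conditions: LiN(i-Pr)2 (1.0 equiv), THF, −78 °C; CO2 (g), −78 °C to 0 °C; aq. HCl to pH 2
Reagents that add atoms: carbon dioxide, O=C=O
Why: The terminal alkyne C–H is by far the kinetically most acidic site and the hindered amide does not add to the ester; the acetylide is trapped by carbon dioxide (acetylide carboxylation) and the stereocentre is untouched.

Step 21
Reactants: 25 8α,9α-O-isopropylidene-7βH,10αH-eremophil-11-ene-3α,8α,9α-triol; 31 (R)-4-[(Z)-2-methylbut-2-enoyloxy]hex-2-ynoic acid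
Product: 32 3-O-[(R)-4-(angeloyloxy)hex-2-ynoyl] derivative of 25
Conditions: DCC, DMAP (5 mol%), CH2Cl2, −20 °C to 0 °C
Reagents that add atoms: none
Why: Steglich esterification at the only free hydroxyl; an alkynoic acid has no alkene geometry to lose, and low temperature with little DMAP keeps the 4-acyloxy-2-ynoate from base-induced isomerisation.

Step 22
Reactants: 32 3-O-[(R)-4-(angeloyloxy)hex-2-ynoyl] derivative of 25
Product: 33 3-O-[(2Z,4R)-4-(angeloyloxy)hex-2-enoyl] derivative of 25
Conditions: H2 (1 atm), Pd/CaCO3 poisoned with Pb(OAc)2, quinoline, EtOAc, rt, stopped after one equivalent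
Reagents that add atoms: none
Why: Lindlar reduction: syn addition of hydrogen to the alkyne gives the Z-enoate, and the poisoned catalyst leaves the 1,1-disubstituted isopropenyl group and the trisubstituted angelate alone.

Step 23
Reactants: 33 3-O-[(2Z,4R)-4-(angeloyloxy)hex-2-enoyl] derivative of 25
Product: 34 CNP0382739.1, 3α-[(2Z,4R)-4-(angeloyloxy)hex-2-enoyloxy]-7βH,10αH-eremophil-11-ene-8α,9α-diol
Conditions: AcOH/H2O (4:1), 40 °C
Reagents that add atoms: none
Why: Acetal hydrolysis in dilute acetic acid; both esters, the Z-enoate and the isopropenyl group tolerate these conditions, and the C3 ester has no neighbouring hydroxyl that could invite acyl migration.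

Compound list

1 | benzoic acid | O=C(O)c1ccccc1 | starting material
2 | dilithium dienediolate of 1,4-dihydrobenzoic acid (not isolated) | [Li+].[Li+].[O-]C([O-])=C1C=CCC=C1 | intermediate
3 | 1-methylcyclohexa-2,5-diene-1-carboxylic acid | CC1(C(=O)O)C=CCC=C1 | intermediate
4 | 2-(2-bromoethyl)-1,3-dioxolane | BrCCC1OCCO1 | starting material
5 | 1-methylcyclohexa-2,5-diene-1-carbonyl chloride (not isolated) | CC1(C(=O)Cl)C=CCC=C1 | intermediate
6 | [2-(1,3-dioxolan-2-yl)ethyl]magnesium bromide (not isolated) | Br[Mg]CCC1OCCO1 | intermediate
7 | 3-(1,3-dioxolan-2-yl)-1-(1-methylcyclohexa-2,5-dien-1-yl)propan-1-one | O=C(CCC1OCCO1)C1(C)C=CCC=C1 | intermediate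
8 | 2-[3-(1-methylcyclohexa-2,5-dien-1-yl)but-3-en-1-yl]-1,3-dioxolane | C=C(CCC1OCCO1)C1(C)C=CCC=C1 | intermediate
9 | 4-[4-(1,3-dioxolan-2-yl)but-1-en-2-yl]-4-methylcyclohexa-2,5-dien-1-one | C=C(CCC1OCCO1)C1(C)C=CC(=O)C=C1 | intermediate
10 | 4-(1-methyl-4-oxocyclohexa-2,5-dien-1-yl)pent-4-enal | O=CCCC(=C)C1(C)C=CC(=O)C=C1 | intermediate
11 | (10βH)-11,12,13-trinoreremophila-4(15),6-diene-1,8-dione, cis-fused | C1=C[C@]2(C)C(=C)CCC(=O)[C@@H]2CC1=O | intermediate
12 | (10βH)-1ξ-hydroxy-11,12,13-trinoreremophila-4(15),6-dien-8-one | C1=C[C@]2(C)C(=C)CCC(O)[C@@H]2CC1=O | intermediate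
13 | O-phenyl thionocarbonate of 12 | C1=C[C@]2(C)C(=C)CCC(OC(=S)Oc3ccccc3)[C@@H]2CC1=O | intermediate
14 | (10βH)-11,12,13-trinoreremophila-4(15),6-dien-8-one | C1=C[C@]2(C)C(=C)CCC[C@@H]2CC1=O | intermediate
15 | (10βH)-8-(trimethylsilyloxy)-11,12,13-trinoreremophila-4(15),6,8-triene (not isolated) | C1=C[C@]2(C)C(=C)CCC[C@@H]2C=C1O[Si](C)(C)C | intermediate
16 | 11,12,13-trinoreremophila-4(15),6,9-trien-8-one | C1=C[C@]2(C)C(=C)CCCC2=CC1=O | intermediate
17 | 3α-hydroxy-11,12,13-trinoreremophila-4(15),6,9-trien-8-one | C1=C[C@]2(C)C(=C)[C@H](O)CCC2=CC1=O | intermediate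
18 | 3α-hydroxy-11,12,13-trinoreremophila-6,9-dien-8-one (C15 β) | C1=C[C@]2(C)[C@@H](C)[C@H](O)CCC2=CC1=O | intermediate
19 | 3α-hydroxy-7-iodo-11,12,13-trinoreremophila-6,9-dien-8-one | IC1=C[C@]2(C)[C@@H](C)[C@H](O)CCC2=CC1=O | intermediate
20 | 3α-hydroxyeremophila-6,9,11-trien-8-one | C=C(C)C1=C[C@]2(C)[C@@H](C)[C@H](O)CCC2=CC1=O | intermediate
21 | 3α-hydroxy-7βH-eremophila-9,11-dien-8-one (isopropenyl α) | C=C(C)[C@@H]1C[C@]2(C)[C@@H](C)[C@H](O)CCC2=CC1=O | intermediate
22 | dilithium 7βH,10αH-eremophila-8,11-diene-3α,8-diolate (not isolated) | C=C(C)[C@@H]1C[C@]2(C)[C@@H](C)[C@H](O[Li])CC[C@H]2C=C1O[Li] | intermediate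
23 | 3α,9α-dihydroxy-7βH,10αH-eremophil-11-en-8-one | C=C(C)[C@@H]1C[C@]2(C)[C@@H](C)[C@H](O)CC[C@H]2[C@H](O)C1=O | intermediate
24 | 7βH,10αH-eremophil-11-ene-3α,8α,9α-triol | C=C(C)[C@@H]1C[C@]2(C)[C@@H](C)[C@H](O)CC[C@H]2[C@H](O)[C@@H]1O | intermediate
25 | 8α,9α-O-isopropylidene-7βH,10αH-eremophil-11-ene-3α,8α,9α-triol | C=C(C)[C@@H]1C[C@]2(C)[C@@H](C)[C@H](O)CC[C@H]2[C@H](OC(C)(C)O3)[C@@H]13 | intermediate
26 | (R)-pent-1-yn-3-ol | C#C[C@@H](CC)O | starting material
27 | angelic acid, (Z)-2-methylbut-2-enoic acid | C/C=C(/C)C(=O)O | starting material
28 | angelic 2,4,6-trichlorobenzoic anhydride (not isolated) | C/C=C(/C)C(=O)OC(=O)c1c(Cl)cc(Cl)cc1Cl | intermediate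
29 | (R)-pent-1-yn-3-yl (Z)-2-methylbut-2-enoate | C#C[C@@H](CC)OC(=O)/C(C)=C\C | intermediate
30 | lithium acetylide of 29 (not isolated) | [Li]C#C[C@@H](CC)OC(=O)/C(C)=C\C | intermediate
31 | (R)-4-[(Z)-2-methylbut-2-enoyloxy]hex-2-ynoic acid | OC(=O)C#C[C@@H](CC)OC(=O)/C(C)=C\C | intermediate
32 | 3-O-[(R)-4-(angeloyloxy)hex-2-ynoyl] derivative of 25 | C=C(C)[C@@H]1C[C@]2(C)[C@@H](C)[C@H](OC(=O)C#C[C@@H](CC)OC(=O)/C(C)=C\C)CC[C@H]2[C@H](OC(C)(C)O3)[C@@H]13 | intermediate
33 | 3-O-[(2Z,4R)-4-(angeloyloxy)hex-2-enoyl] derivative of 25 | C=C(C)[C@@H]1C[C@]2(C)[C@@H](C)[C@H](OC(=O)/C=C\[C@@H](CC)OC(=O)/C(C)=C\C)CC[C@H]2[C@H](OC(C)(C)O3)[C@@H]13 | intermediate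
34 | CNP0382739.1, 3α-[(2Z,4R)-4-(angeloyloxy)hex-2-enoyloxy]-7βH,10αH-eremophil-11-ene-8α,9α-diol | C=C(C)[C@@H]1C[C@]2(C)[C@@H](C)[C@H](OC(=O)/C=C\[C@@H](CC)OC(=O)/C(C)=C\C)CC[C@H]2[C@H](O)[C@@H]1O | target

Total step count: 23. Longest linear sequence: 21 steps from benzoic acid 1 (steps 1–18 and 21–23); the side-chain acid 31 takes 2 steps (19 and 20) from 26 and 27.

Least certain steps

For the key step, step 6, the most likely failure is insufficient discrimination between the two enone arms. The all-carbon tether with its trigonal C4 holds the enaminol differently from the heteroatom tethers for which this catalyst class is best documented, and a slow six-ring closure would let self-condensation of the aliphatic aldehyde compete. The fallback gives up asymmetric catalysis and closes the same bond by a radical. It sets out from 10: Pinnick oxidation (NaClO2, NaH2PO4, 2-methylbut-2-ene) gives 4-(1-methyl-4-oxocyclohexa-2,5-dien-1-yl)pent-4-enoic acid F1, which is converted with (PhSe)2 and PBu3 into the Se-phenyl selenoester F2. Treatment with Bu3SnH and AIBN generates the acyl radical, whose 6-exo attack on C10 gives the racemic cis-fused ene-dione F3. Separation on a chiral stationary phase returns the route at 11.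

For step 11 the risk is poor facial selectivity in the oxygen transfer, since chair-like axial delivery to the β face may compete despite the syn-axial methyl, together with over-oxidation to the enone. The fallback fixes the face by epoxidation and sets out from 16. RhCl3·3H2O in ethanol moves the exocyclic double bond into the ring to give 11,12,13-trinoreremophila-3,6,9-trien-8-one F4. mCPBA epoxidises this only electron-rich alkene on the α face, the β face being closed by the adjacent axial methyl, to give 3α,4α-epoxy-11,12,13-trinoreremophila-6,9-dien-8-one F5. Me3SiOTf with 2,6-lutidine and then DBU opens the tertiary C4–O bond with loss of a C15 proton to give 3α-(trimethylsilyloxy)-11,12,13-trinoreremophila-4(15),6,9-trien-8-one F6. K2CO3 in methanol removes the silyl group and the route is rejoined at 17.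

For step 15 the risks are hydride delivery to the wrong enone arm or a second reduction, and, during protonation and equilibration at C7, either the wrong epimer or migration of the side-chain double bond into conjugation. The fallback separates the reduction from the isopropenyl group and sets out from 18. Hydrogenation over RhCl(PPh3)3 saturates only the disubstituted C6–C7 bond of the cross-conjugated dienone and gives 3α-hydroxy-11,12,13-trinoreremophil-9-en-8-one F7. Palladium-catalysed α-alkenylation of its kinetic C7 enolate (LiN(SiMe3)2, Pd2(dba)3, P(t-Bu)3, 2-bromopropene) then attaches the isopropenyl group on the open α face and rejoins the route at 21.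

For step 16 the risk is inefficient oxidation of the lithium enolate in the residue left after removal of ammonia (proton exchange that scrambles the enolate, or reduction of the ketone by excess metal). The fallback isolates the enolate as a silyl ether and sets out from 21. Li in NH3 followed by Me3SiCl and Et3N gives 3α,8-bis(trimethylsilyloxy)-7βH,10αH-eremophila-8,11-diene F8. Rubottom oxidation with one equivalent of mCPBA and NaHCO3 at −20 °C, where the enol ether reacts far faster than the isopropenyl group, gives 3α,9α-bis(trimethylsilyloxy)-7βH,10αH-eremophil-11-en-8-one F9. K2CO3 in methanol removes both silyl groups and returns 23.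

For step 21 the risk is base-induced isomerisation of the 4-acyloxy-2-ynoate towards the allenoate, or addition of DMAP to the activated ynoate, with over-reduction in the following semi-hydrogenation as a further hazard. The fallback makes the Z-alkene by olefination and sets out from 25 and 29. Esterification of 25 with (diphenoxyphosphoryl)acetic acid and DCC gives the phosphonoacetate F10. Semi-hydrogenation of 29 over Pd/CaCO3 poisoned with Pb(OAc)2 gives (R)-pent-1-en-3-yl (Z)-2-methylbut-2-enoate F11, and ozonolysis (O3, CH2Cl2, −78 °C, then Me2S), which spares the electron-poor angelate alkene, gives (R)-1-oxobutan-2-yl (Z)-2-methylbut-2-enoate F12. A Z-selective Horner–Wadsworth–Emmons reaction of F10 with F12 (NaH, THF, −78 °C) rejoins the route at 33, bypassing 32.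

Further compounds

F1 | step 6 | 4-(1-methyl-4-oxocyclohexa-2,5-dien-1-yl)pent-4-enoic acid | OC(=O)CCC(=C)C1(C)C=CC(=O)C=C1
F2 | step 6 | Se-phenyl 4-(1-methyl-4-oxocyclohexa-2,5-dien-1-yl)pent-4-eneselenoate | O=C(CCC(=C)C1(C)C=CC(=O)C=C1)[Se]c1ccccc1
F3 | step 6 | racemic cis-fused ene-dione (11 with its mirror image) | C1=C[C@]2(C)C(=C)CCC(=O)[C@@H]2CC1=O.C1=C[C@@]2(C)C(=C)CCC(=O)[C@H]2CC1=O
F4 | step 11 | 11,12,13-trinoreremophila-3,6,9-trien-8-one | C1=C[C@]2(C)C(C)=CCCC2=CC1=O
F5 | step 11 | 3α,4α-epoxy-11,12,13-trinoreremophila-6,9-dien-8-one | C1=C[C@]2(C)[C@]3(C)O[C@@H]3CCC2=CC1=O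
F6 | step 11 | 3α-(trimethylsilyloxy)-11,12,13-trinoreremophila-4(15),6,9-trien-8-one | C1=C[C@]2(C)C(=C)[C@H](O[Si](C)(C)C)CCC2=CC1=O
F7 | step 15 | 3α-hydroxy-11,12,13-trinoreremophil-9-en-8-one | C1C[C@]2(C)[C@@H](C)[C@H](O)CCC2=CC1=O
F8 | step 16 | 3α,8-bis(trimethylsilyloxy)-7βH,10αH-eremophila-8,11-diene | C=C(C)[C@@H]1C[C@]2(C)[C@@H](C)[C@H](O[Si](C)(C)C)CC[C@H]2C=C1O[Si](C)(C)C
F9 | step 16 | 3α,9α-bis(trimethylsilyloxy)-7βH,10αH-eremophil-11-en-8-one | C=C(C)[C@@H]1C[C@]2(C)[C@@H](C)[C@H](O[Si](C)(C)C)CC[C@H]2[C@H](O[Si](C)(C)C)C1=O
F10 | step 21 | 3-O-[(diphenoxyphosphoryl)acetyl] derivative of 25 | C=C(C)[C@@H]1C[C@]2(C)[C@@H](C)[C@H](OC(=O)CP(=O)(Oc4ccccc4)Oc5ccccc5)CC[C@H]2[C@H](OC(C)(C)O3)[C@@H]13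
F11 | step 21 | (R)-pent-1-en-3-yl (Z)-2-methylbut-2-enoate | C=C[C@@H](CC)OC(=O)/C(C)=C\C
F12 | step 21 | (R)-1-oxobutan-2-yl (Z)-2-methylbut-2-enoate | O=C[C@@H](CC)OC(=O)/C(C)=C\C
A1 | alternative 1 | ring A neopentyl iodide carrying the 8,9-acetonide and the (E)-2-methylallyl phenyl sulfone | IC[C@]2(C)[C@@H](C)[C@H](O[Si](C)(C)C(C)(C)C)CC[C@H]2[C@H](OC(C)(C)O3)[C@H]3/C=C(\C)CS(=O)(=O)c4ccccc4
A2 | alternative 1 | 3-O-tert-butyldimethylsilyl eremophil-11-ene-3α,8α,9α-triol 8,9-acetonide | C=C(C)[C@@H]1C[C@]2(C)[C@@H](C)[C@H](O[Si](C)(C)C(C)(C)C)CC[C@H]2[C@H](OC(C)(C)O3)[C@@H]13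
A3 | alternative 2 | ring A α-silyloxy aldehyde carrying a prenyl group on C5 | CC(C)=CC[C@]2(C)[C@@H](C)[C@H](OCc3ccc(OC)cc3)CC[C@H]2[C@H](O[Si](C)(C)C(C)(C)C)C=O
A4 | alternative 2 | 3-O-(4-methoxybenzyl) 9-O-tert-butyldimethylsilyl eremophil-11-ene-3α,8β,9α-triol | C=C(C)[C@@H]1C[C@]2(C)[C@@H](C)[C@H](OCc3ccc(OC)cc3)CC[C@H]2[C@H](O[Si](C)(C)C(C)(C)C)[C@H]1O
A5 | alternative 3 | acyclic triene with E β-methyl enoate, 8,9-acetonide and 1-silyloxy diene | COC(=O)/C=C(\C)C[C@@H](C(C)=C)[C@H]1OC(C)(C)O[C@H]1/C=C/C=C/O[Si](C)(C)C(C)(C)C
A6 | alternative 3 | trans-fused octalin methyl ester with 3β-silyloxy group and 8,9-acetonide | C=C(C)[C@@H]1C[C@]2(C)[C@@H](C(=O)OC)[C@@H](O[Si](C)(C)C(C)(C)C)C=C[C@H]2[C@H](OC(C)(C)O3)[C@@H]13
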